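- Count amounts, not percents: the same percent of a larger charge is a larger amount, so turn each reading of X plus E into the [Q] used up.

| flask | Q | remark | time |
|---|---|---|---|
| Saturday's | 0.33 M | run made earlier |  |
| Friday's | 1.1 M | run made earlier |  |
| midnight | 0.25 M |  | 80 min |
| dawn | 0.50 M |  | 80 min |
| dusk | 1.0 M |  | 80 min |

| run | time / min | X / % | E / % |
|---|---|---|---|
| Saturday's | 2.00 | 2.9 | 0 |
| Saturday's | 6.00 | 6.5 | 0.1 |
| Saturday's | 12.0 | 12.6 | 1.8 |
| Saturday's | 15.0 | 15.0 | 2.4 |
| Saturday's | 25.0 | 22.3 | 7.4 |
| Saturday's | 30.0 | 25.2 | 10.3 |
| Saturday's | 40.0 | 29.8 | 16.9 |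
| Friday's | 2.00 | 1.4 | 0.5 |
| Friday's | 6.00 | 2.2 | 0 |
| Friday's | 12.0 | 3.9 | 0.7 |
| Friday's | 15.0 | 4.7 | 1.1 |
| Friday's | 25.0 | 6.5 | 2.1 |
| Friday's | 30.0 | 7.5 | 3.1 |
| Friday's | 40.0 | 9.4 | 5.0 |

(standard deviation of a reading: 0.3 percentage points)

- steps under discussion: Q -> X; X <-> E
- "hardly changes" means that all values lie within two and a half points (for a concentration: within two and a half percent of the largest)

1. share of X in all that became X or E for midnight, dawn, dusk, in this order
2. the course of these numbers from the first flask to the last (hardly changes / rises all the way / falls all the way / rises, then falls / falls, then rises)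

- Way one, Saturday's run: at 40.0 min it has used Q at 3.85 mM/min.
- Way two, Friday's run: with a charge 3.33 times as large, it gives 3.96 mM/min at the same time. The two agree, so you may trust a feed of Q into X that ignores [Q], zero order in the usual term, and take their mean, 3.91 mM/min.
- At 2.00 min the two ways part: Friday's gives 10.5 mM/min and Saturday's 4.79 mM/min. Friday's is the one that cheats: a single scatter there is worth 1.65 mM/min, and its reading at 6.00 min already gives 4.03 mM/min.
- For midnight, the charge over the feed gives 64.0 min; call this the emptying time. While that feed lasts, the fraction of the charge left as Q at time t is then one minus t over the emptying time.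
- Now take both ends. Dawn's emptying time is 128 min and dusk's 256 min, both beyond 80 min, so both are fed throughout and I expect their shares close together. Midnight's lies short of 80 min, so in this reckoning its feed ends before then while X goes on passing into E, and I expect a lower share there.
- Beware one limit: the runs show this feed only down to [Q] = 176 mM, and midnight's emptying time reaches below that.
- The forecast reads 36%, 45%, 45%, rises all the way, and says “Midnight exhausts Q near 64 min”. That is my emptying time too, so the two are no test of each other.
- Midnight, dawn and dusk give 42.1%, 47.3%, 47.8%, rises all the way: the forecast's shape stands, and midnight lies 6.1 percentage points above its point.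

    Q → X, rate k1*[Q]/(1 + ([Q]/sat1)) (30.0 mM, k = 0.00240 /s)
    X ⇌ E (K = 5.87, k = 4.11 × 10⁻⁴ /s)

- Midnight at 80 min, past its emptying time 64.0 min, still holds 3.17% of its Q, and X is still being made there, at 0.472 of the rate at which it is used up, each step taken net. For dawn, the emptying time 128 min leaves 37.5% of the Q at 80 min, and dawn holds 36.9%.

The readings are simulated with made-up constants, noise included.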